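The route rests on disconnecting the chalcone at its C(=O)–Cα bond, so that the base-labile (2R,3S)-flavanone (C2 open to retro-oxa-Michael, C3 enolisable) never meets aldol conditions. The key step is a rhodium-catalysed, atom-economic hydroacylation: 2,4-dihydroxybenzaldehyde adds its formyl C–H across the terminal alkyne of a MOM-protected 3-(5-ethynyl-2-oxyphenyl)flavanone, giving the E-enone in one operation. It exploits the free hydroxyl on C2' of the resorcinol ring, ortho to the carbonyl, as the built-in chelating group. The flavanone C2 centre comes from an asymmetric conjugate arylation of a chromone; C3 is arylated through the enol silane, trans by thermodynamics.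

Key step: step 8

Remark: (S)-t-BuPyOx is assumed to deliver the (R)-flavanone in step 2; if the sense of induction proves opposite, (R)-t-BuPyOx is used instead.

Step 1
Reactants: 1 7-hydroxy-4H-chromen-4-one
Product: 2 7-(methoxymethoxy)-4H-chromen-4-one
Conditions: MOMCl, K2CO3, acetone, 0 °C → rt
Reagents that add atoms: chloromethyl methyl ether (MOMCl), COCCl
Why: Williamson-type O-alkylation of the acidic 7-OH gives the MOM acetal, which should survive every later step and fall only to acid at the end.

Step 2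
Reactants: 2 7-(methoxymethoxy)-4H-chromen-4-one; 3 [4-(methoxymethoxy)phenyl]boronic acid
Product: 4 (R)-7-(methoxymethoxy)-2-[4-(methoxymethoxy)phenyl]chroman-4-one
Conditions: Pd(OCOCF3)2 (5 mol %), (S)-t-BuPyOx (6 mol %), NH4PF6 (30 mol %), H2O (5 equiv), ClCH2CH2Cl, 60 °C
Reagents that add atoms: none
Why: Asymmetric conjugate addition of an arylboronic acid to a chromone under cationic divalent palladium/pyridine-oxazoline catalysis, in which the aryl–palladium species inserts C2=C3 on the face left open by the tert-butyl group of the ligand and so sets C2 as R, while the base-free aqueous medium protonates the enolate without opening ring C.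

Step 3
Reactants: 4 (R)-7-(methoxymethoxy)-2-[4-(methoxymethoxy)phenyl]chroman-4-one
Product: 5 (R)-{[7-(methoxymethoxy)-2-[4-(methoxymethoxy)phenyl]-2H-chromen-4-yl]oxy}trimethylsilane
Conditions: TMSOTf, Et3N, CH2Cl2, −78 → 0 °C; non-aqueous work-up, used crude
Reagents that add atoms: trimethylsilyl trifluoromethanesulfonate, C[Si](C)(C)OS(=O)(=O)C(F)(F)F
Why: Soft enolisation gives the enol silane without a free enolate, so the retro-oxa-Michael opening that would racemise C2 should be avoided.

Step 4
Reactants: 6 2-bromo-4-iodophenol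
Product: 7 2-bromo-4-iodo-1-(methoxymethoxy)benzene
Conditions: MOMCl, K2CO3, acetone, rt
Reagents that add atoms: chloromethyl methyl ether (MOMCl), COCCl
Why: Williamson-type O-alkylation of the phenol gives an acetal that tolerates the organometallic steps ahead.

Step 5
Reactants: 7 2-bromo-4-iodo-1-(methoxymethoxy)benzene; 8 ethynyltri(propan-2-yl)silane
Product: 9 {[3-bromo-4-(methoxymethoxy)phenyl]ethynyl}tri(propan-2-yl)silane
Conditions: PdCl2(PPh3)2 (2 mol %), CuI (4 mol %), Et3N, THF, rt
Reagents that add atoms: none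
Why: Sonogashira coupling should occur only at the C–I bond, which adds to zerovalent palladium far faster at room temperature than the ortho-substituted C–Br bond.

Step 6
Reactants: 5 (R)-{[7-(methoxymethoxy)-2-[4-(methoxymethoxy)phenyl]-2H-chromen-4-yl]oxy}trimethylsilane; 9 {[3-bromo-4-(methoxymethoxy)phenyl]ethynyl}tri(propan-2-yl)silane
Product: 10 (2R,3S)-7-(methoxymethoxy)-3-{2-(methoxymethoxy)-5-[(triisopropylsilyl)ethynyl]phenyl}-2-[4-(methoxymethoxy)phenyl]chroman-4-one
Conditions: Pd(OAc)2 (5 mol %), P(t-Bu)3 (10 mol %), Bu3SnF, CsF, toluene, 85 °C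
Reagents that add atoms: none
Why: Fluoride-promoted palladium-catalysed α-arylation of an enol silane (Kuwajima–Urabe/Hartwig type) forms the C3–aryl bond without strong base; the aryl group should enter anti to the C2 aryl and any cis isomer should equilibrate through the enol to the trans-diequatorial (2R,3S) product, C2 being untouched.

Step 7
Reactants: 10 (2R,3S)-7-(methoxymethoxy)-3-{2-(methoxymethoxy)-5-[(triisopropylsilyl)ethynyl]phenyl}-2-[4-(methoxymethoxy)phenyl]chroman-4-one
Product: 12 (2R,3S)-3-[5-ethynyl-2-(methoxymethoxy)phenyl]-7-(methoxymethoxy)-2-[4-(methoxymethoxy)phenyl]chroman-4-one, via silver acetylide 11 (not isolated)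
Conditions: AgF, MeOH/MeCN, rt, dark; then 1 M HCl
Reagents that add atoms: none
Why: Silver-mediated protiodesilylation, in which fluoride activates silicon, silver captures the acetylide and dilute acid protonates it, should remove the bulky silyl group under near-neutral conditions that spare the MOM acetals and the epimerisable flavanone.

Step 8
Reactants: 12 (2R,3S)-3-[5-ethynyl-2-(methoxymethoxy)phenyl]-7-(methoxymethoxy)-2-[4-(methoxymethoxy)phenyl]chroman-4-one; 13 2,4-dihydroxybenzaldehyde
Product: 14 (2R,3S)-3-{5-[(E)-3-(2,4-dihydroxyphenyl)-3-oxoprop-1-en-1-yl]-2-(methoxymethoxy)phenyl}-7-(methoxymethoxy)-2-[4-(methoxymethoxy)phenyl]chroman-4-one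
Conditions: [RhCl(cod)]2 (2.5 mol %), dppf (5 mol %), Na2CO3 (10 mol %), toluene/1,4-dioxane, 90 °C
Reagents that add atoms: none
Why: The C2'-phenoxide of 13 binds monovalent rhodium and the formyl C–H adds oxidatively to give a five-membered O,C-chelated acyl(hydrido)rhodium species in which decarbonylation is suppressed; syn hydrometalation of the terminal alkyne of 12 places rhodium on the terminal carbon, and C–C reductive elimination forms the C(=O)–Cα bond and releases the enone. The closest known reaction type is the chelation-assisted intermolecular hydroacylation of alkynes with salicylaldehydes. No ring is closed and no stereocentre is created; the E geometry follows from syn addition of acyl and hydrogen across the triple bond. The step needs linear over branched regioselectivity, which the bulky aryl terminus of 12 and the wide-bite-angle dppf ligand should secure. It also needs reaction through the C2'-OH and not the more acidic C4'-OH, which only the chelate-forming ortho hydroxyl can provide. The nearly neutral medium should leave C2 and C3 of ring C untouched, which a base-mediated Claisen–Schmidt condensation would not.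

Step 9
Reactants: 14 (2R,3S)-3-{5-[(E)-3-(2,4-dihydroxyphenyl)-3-oxoprop-1-en-1-yl]-2-(methoxymethoxy)phenyl}-7-(methoxymethoxy)-2-[4-(methoxymethoxy)phenyl]chroman-4-one
Product: 15 (2R,3S)-3-{5-[(E)-3-(2,4-dihydroxyphenyl)-3-oxoprop-1-en-1-yl]-2-hydroxyphenyl}-7-hydroxy-2-(4-hydroxyphenyl)chroman-4-one
Conditions: HCl (3 M aq), MeOH/THF, 45 °C
Reagents that add atoms: none
Why: Acid-catalysed transacetalisation of the three MOM ethers to methanol should free the phenols while the hydrogen-bonded 2'-hydroxychalcone and the flavanone, whose C3 already sits in its thermodynamic trans arrangement, are not opened or enolised to a harmful extent under mild acid.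

Compound list
1 | 7-hydroxy-4H-chromen-4-one | O=c1ccoc2cc(O)ccc12 | starting material
2 | 7-(methoxymethoxy)-4H-chromen-4-one | COCOc1ccc2c(c1)occc2=O | intermediate
3 | [4-(methoxymethoxy)phenyl]boronic acid | COCOc1ccc(B(O)O)cc1 | starting material
4 | (R)-7-(methoxymethoxy)-2-[4-(methoxymethoxy)phenyl]chroman-4-one | O=C1C[C@H](c2ccc(OCOC)cc2)Oc2cc(OCOC)ccc21 | intermediate
5 | (R)-{[7-(methoxymethoxy)-2-[4-(methoxymethoxy)phenyl]-2H-chromen-4-yl]oxy}trimethylsilane | C[Si](C)(C)OC1=C[C@H](c2ccc(OCOC)cc2)Oc2cc(OCOC)ccc21 | intermediate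
6 | 2-bromo-4-iodophenol | Oc1ccc(I)cc1Br | starting material
7 | 2-bromo-4-iodo-1-(methoxymethoxy)benzene | COCOc1ccc(I)cc1Br | intermediate
8 | ethynyltri(propan-2-yl)silane | C#C[Si](C(C)C)(C(C)C)C(C)C | starting material
9 | {[3-bromo-4-(methoxymethoxy)phenyl]ethynyl}tri(propan-2-yl)silane | COCOc1ccc(C#C[Si](C(C)C)(C(C)C)C(C)C)cc1Br | intermediate
10 | (2R,3S)-7-(methoxymethoxy)-3-{2-(methoxymethoxy)-5-[(triisopropylsilyl)ethynyl]phenyl}-2-[4-(methoxymethoxy)phenyl]chroman-4-one (2,3-trans) | CC(C)[Si](C#Cc1ccc(OCOC)c([C@@H]2C(=O)c3ccc(OCOC)cc3O[C@H]2c2ccc(OCOC)cc2)c1)(C(C)C)C(C)C | intermediate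
11 | silver acetylide of alkyne 12 (not isolated) | [Ag]C#Cc1ccc(OCOC)c([C@@H]2C(=O)c3ccc(OCOC)cc3O[C@H]2c2ccc(OCOC)cc2)c1 | intermediate
12 | (2R,3S)-3-[5-ethynyl-2-(methoxymethoxy)phenyl]-7-(methoxymethoxy)-2-[4-(methoxymethoxy)phenyl]chroman-4-one | C#Cc1ccc(OCOC)c([C@@H]2C(=O)c3ccc(OCOC)cc3O[C@H]2c2ccc(OCOC)cc2)c1 | intermediate
13 | 2,4-dihydroxybenzaldehyde | O=Cc1ccc(O)cc1O | starting material
14 | (2R,3S)-3-{5-[(E)-3-(2,4-dihydroxyphenyl)-3-oxoprop-1-en-1-yl]-2-(methoxymethoxy)phenyl}-7-(methoxymethoxy)-2-[4-(methoxymethoxy)phenyl]chroman-4-one | O=C(/C=C/c1ccc(OCOC)c([C@@H]2C(=O)c3ccc(OCOC)cc3O[C@H]2c2ccc(OCOC)cc2)c1)c1ccc(O)cc1O | intermediate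
15 | (2R,3S)-3-{5-[(E)-3-(2,4-dihydroxyphenyl)-3-oxoprop-1-en-1-yl]-2-hydroxyphenyl}-7-hydroxy-2-(4-hydroxyphenyl)chroman-4-one | O=C(/C=C/c1ccc(O)c([C@@H]2C(=O)c3ccc(O)cc3O[C@H]2c2ccc(O)cc2)c1)c1ccc(O)cc1O | target

Total step count: 9. Longest linear sequence: 7 steps (steps 1, 2, 3, 6, 7, 8, 9).

Steps most likely to fail

Step 6. Reductive elimination at the crowded C3 position may be slow, so that β-hydride elimination from the palladium enolate (dehydrogenation towards the flavone) takes over. Fluoride-induced enolisation with opening and reclosure of ring C could also erode the configuration at C2. The fallback reverses the polarity of the coupling and sets out from 5 and 9. Treating 5 with N-bromosuccinimide in THF at −78 °C should give (2S,3S)-3-bromo-7-(methoxymethoxy)-2-[4-(methoxymethoxy)phenyl]chroman-4-one F1, bromine entering anti to the C2 aryl. Bromine–lithium exchange on 9 with n-BuLi in THF at −78 °C should give {2-(methoxymethoxy)-5-[(triisopropylsilyl)ethynyl]phenyl}lithium F2, which ZnCl2 converts into chloro{2-(methoxymethoxy)-5-[(triisopropylsilyl)ethynyl]phenyl}zinc F3. A nickel-catalysed Negishi arylation of the secondary α-bromoketone F1 with F3 (NiCl2(dme), a pybox ligand, glyme/THF, −30 °C) proceeds through a C3 radical that should be captured anti to the C2 aryl. The fallback returns to the route at 10.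

Step 8. The hydrometalation may lose linear/branched regiocontrol, the terminal alkyne may oligomerise on rhodium, the acylrhodium hydride may decarbonylate, or the more acidic C4'-OH may sequester the catalytic base. The fallback forms the same bond by carbonyl addition and oxidation and sets out from 12 and 13. Double protection of 13 (MOMCl, NaH, DMF) should give 2,4-bis(methoxymethoxy)benzaldehyde F4. Hydroboration of 12 with dicyclohexylborane (toluene, 0 °C) should give the (E)-alkenyl(dicyclohexyl)borane F5, and boron–zinc exchange with Et2Zn at −78 °C the (E)-alkenyl(ethyl)zinc F6. In the same flask F6 should add to F4 (catalytic N,N-dimethylaminoethanol, 0 °C) to give the allylic alcohol F7 as a mixture at the carbinol centre; organozincs of this kind should ignore the ring C ketone. Oxidation with MnO2 in CH2Cl2 should give the fully MOM-protected chalcone F8, and the acid conditions of step 9 should then remove all four MOM groups. The fallback returns to the route at 15.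

Step 9. During MOM cleavage the acid may promote oxa-Michael closure of the new 2'-hydroxychalcone onto its enone, addition of methanol to the enone, or ionisation of the benzylic C2–O bond. The fallback removes the acetals before the chalcone exists and sets out from 12. Treating 12 with HCl in MeOH/THF should give (2R,3S)-3-(5-ethynyl-2-hydroxyphenyl)-7-hydroxy-2-(4-hydroxyphenyl)chroman-4-one F9. Hydroacylation of F9 with 13 under the conditions of step 8 then becomes the final step, so the enone never meets acid. The fallback returns to the route at 15.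

Further compounds
F1 | step 6 | (2S,3S)-3-bromo-7-(methoxymethoxy)-2-[4-(methoxymethoxy)phenyl]chroman-4-one (2,3-trans) | Br[C@@H]1C(=O)c2ccc(OCOC)cc2O[C@H]1c1ccc(OCOC)cc1
F2 | step 6 | {2-(methoxymethoxy)-5-[(triisopropylsilyl)ethynyl]phenyl}lithium | [Li]c1cc(C#C[Si](C(C)C)(C(C)C)C(C)C)ccc1OCOC
F3 | step 6 | chloro{2-(methoxymethoxy)-5-[(triisopropylsilyl)ethynyl]phenyl}zinc | Cl[Zn]c1cc(C#C[Si](C(C)C)(C(C)C)C(C)C)ccc1OCOC
F4 | step 8 | 2,4-bis(methoxymethoxy)benzaldehyde | COCOc1ccc(C=O)c(OCOC)c1
F5 | step 8 | dicyclohexyl{(E)-2-[4-(methoxymethoxy)-3-[(2R,3S)-7-(methoxymethoxy)-2-[4-(methoxymethoxy)phenyl]-4-oxochroman-3-yl]phenyl]ethenyl}borane | C1CCCCC1B(/C=C/c1ccc(OCOC)c([C@@H]2C(=O)c3ccc(OCOC)cc3O[C@H]2c2ccc(OCOC)cc2)c1)C1CCCCC1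
F6 | step 8 | ethyl{(E)-2-[4-(methoxymethoxy)-3-[(2R,3S)-7-(methoxymethoxy)-2-[4-(methoxymethoxy)phenyl]-4-oxochroman-3-yl]phenyl]ethenyl}zinc | CC[Zn]/C=C/c1ccc(OCOC)c([C@@H]2C(=O)c3ccc(OCOC)cc3O[C@H]2c2ccc(OCOC)cc2)c1
F7 | step 8 | (2R,3S)-3-{5-[(E)-3-[2,4-bis(methoxymethoxy)phenyl]-3-hydroxyprop-1-en-1-yl]-2-(methoxymethoxy)phenyl}-7-(methoxymethoxy)-2-[4-(methoxymethoxy)phenyl]chroman-4-one (both carbinol configurations) | OC(/C=C/c1ccc(OCOC)c([C@@H]2C(=O)c3ccc(OCOC)cc3O[C@H]2c2ccc(OCOC)cc2)c1)c1ccc(OCOC)cc1OCOC
F8 | step 8 | (2R,3S)-3-{5-[(E)-3-[2,4-bis(methoxymethoxy)phenyl]-3-oxoprop-1-en-1-yl]-2-(methoxymethoxy)phenyl}-7-(methoxymethoxy)-2-[4-(methoxymethoxy)phenyl]chroman-4-one | O=C(/C=C/c1ccc(OCOC)c([C@@H]2C(=O)c3ccc(OCOC)cc3O[C@H]2c2ccc(OCOC)cc2)c1)c1ccc(OCOC)cc1OCOC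
F9 | step 9 | (2R,3S)-3-(5-ethynyl-2-hydroxyphenyl)-7-hydroxy-2-(4-hydroxyphenyl)chroman-4-one | C#Cc1ccc(O)c([C@@H]2C(=O)c3ccc(O)cc3O[C@H]2c2ccc(O)cc2)c1
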